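The route rests on cutting the bond between the first and second carbon of both heptyl chains. In ring A the chain stands on C2 beside the C1 carboxyl. In ring B it stands on C6′ beside the C1′ carboxyl. Each first chain carbon therefore corresponds to a benzylic methyl group made acidic by the neighbouring ester. Double lateral lithiation and double SN2 hexylation add twelve carbons in one operation. The substrate is the dimethyl diaryl ether, held as a bis(tert-butyl ester) with the C2′ phenol as a MOM ether. Both of its rings come from methyl orsellinate. Its C6–O–C4′ bridge arises from a depside by Smiles rearrangement.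

Key step: step 9

Remark: the target has no stereocentre and its diaryl ether axis rotates freely, so it is achiral and the route needs no stereocontrol.

Numbering:
- Ring A: C1 carboxyl, C2 chain, C4 OMe, C6 ether oxygen.
- Ring B: C1′ carboxyl, C2′ OH, C3′ H, C4′ ether oxygen, C5′ OMe, C6′ chain.
- Monomers carry orsellinate numbering: C1 ester, C2 OH, C4 OH, C6 methyl.

Step 1
Reactants: 1 methyl orsellinate (methyl 2,4-dihydroxy-6-methylbenzoate)
Product: 2 methyl 2-hydroxy-4-methoxy-6-methylbenzoate (methyl everninate)
Conditions: MeI (1.05 equiv), K2CO3 (1.1 equiv), acetone, reflux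
Reagents that add atoms: methyl iodide, CI
Why: Williamson ether synthesis in which the free, more acidic C4 hydroxyl reacts while the C2 hydroxyl is held in a hydrogen bond to the ester carbonyl, so one equivalent of methyl iodide should methylate O4 only.

Step 2
Reactants: 2 methyl 2-hydroxy-4-methoxy-6-methylbenzoate
Product: 3 2-hydroxy-4-methoxy-6-methylbenzoic acid (everninic acid)
Conditions: KOH, DMSO–H2O, 90 °C; then cold 2 M HCl
Reagents that add atoms: potassium hydroxide, [K+].[OH-]
Why: Saponification of a doubly ortho-flanked salicylate needs the poorly solvated hydroxide of aqueous DMSO, and acidification in the cold should spare the electron-rich acid from decarboxylation.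

Step 3
Reactants: 1 methyl orsellinate
Product: 4 methyl 5-bromo-2,4-dihydroxy-6-methylbenzoate (bromine between the C4 hydroxyl and the methyl group)
Conditions: NBS (1.0 equiv), MeCN, −10 to 0 °C
Reagents that add atoms: N-bromosuccinimide, O=C1CCC(=O)N1Br
Why: Electrophilic aromatic bromination should go to C5, which is para to the C2 hydroxyl and ortho to the C4 hydroxyl and is the usual halogenation site of β-resorcylate esters, whereas C3 between two oxygens reacts more slowly, and the product is purified by crystallisation.

Step 4
Reactants: 4 methyl 5-bromo-2,4-dihydroxy-6-methylbenzoate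
Product: 5 methyl 2,4-dihydroxy-5-methoxy-6-methylbenzoate
Conditions: NaOMe (6 equiv, in MeOH), CuBr (0.2 equiv), DMF, 110 °C, N2; then cold dil. HCl
Reagents that add atoms: sodium methoxide, [Na+].[O-]C
Why: Copper-catalysed Ullmann-type methoxylation of an ortho-bromophenol, the reaction type that converts 5-bromovanillin into syringaldehyde, is helped by copper binding to the neighbouring phenoxide, and ester exchange with methoxide is degenerate.

Step 5
Reactants: 3 everninic acid; 5 methyl 2,4-dihydroxy-5-methoxy-6-methylbenzoate
Product: 6 depside methyl 2-hydroxy-4-[(2-hydroxy-4-methoxy-6-methylbenzoyl)oxy]-5-methoxy-6-methylbenzoate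
Conditions: DCC (1.1 equiv), toluene–Et2O, rt
Reagents that add atoms: none
Why: Carbodiimide esterification as practised for lichen depsides should acylate only the non-chelated C4 hydroxyl of 5, because the two hydroxyls ortho to a carbonyl group are hydrogen-bonded and hindered.

Step 6
Reactants: 6 depside
Product: 8 2-(4-carboxy-5-hydroxy-2-methoxy-3-methylphenoxy)-4-methoxy-6-methylbenzoic acid, via Smiles monoacid 7 (not isolated)
Conditions: K2CO3 (1.1 equiv), dry DMSO, rt; then aq KOH, 90 °C, same flask; then cold 2 M HCl
Reagents that add atoms: potassium hydroxide, [K+].[OH-]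
Why: In the Smiles rearrangement the ring A phenoxide attacks C4′ ipso through a six-membered spiro Meisenheimer adduct stabilised by the para ester at C1′, which the still protonated and less acidic C2′ hydroxyl holds coplanar by chelation; the ring A carboxylate then leaves irreversibly, and hot KOH saponifies the remaining methyl ester.

Step 7
Reactants: 8 diacid
Product: 9 tert-butyl 2-[4-(tert-butoxycarbonyl)-5-hydroxy-2-methoxy-3-methylphenoxy]-4-methoxy-6-methylbenzoate
Conditions: Cl3CC(=NH)OtBu (5 equiv), CH2Cl2–THF, rt
Reagents that add atoms: tert-butyl 2,2,2-trichloroacetimidate, CC(C)(C)OC(=N)C(Cl)(Cl)Cl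
Why: Trichloroacetimidate esterification alkylates the carboxyl oxygens with the tert-butyl cation released from the protonated imidate, so the doubly ortho-flanked carbonyl carbons need not be attacked, and without a Lewis acid the chelated phenol should stay free.

Step 8
Reactants: 9 bis(tert-butyl ester) phenol; 10 chloromethyl methyl ether
Product: 11 tert-butyl 2-[4-(tert-butoxycarbonyl)-2-methoxy-5-(methoxymethoxy)-3-methylphenoxy]-4-methoxy-6-methylbenzoate
Conditions: NaH (1.2 equiv), MOMCl (1.3 equiv), DMF, 0 °C to rt
Reagents that add atoms: chloromethyl methyl ether (10), COCCl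
Why: Williamson-type O-alkylation in which sodium hydride breaks the chelate by forming the C2′ phenoxide, which displaces chloride from MOMCl under conditions that tert-butyl esters tolerate.

Step 9
Reactants: 11 dimethyl precursor; 12 1-iodohexane (two equivalents consumed)
Product: 14 tert-butyl 2-[4-(tert-butoxycarbonyl)-3-heptyl-2-methoxy-5-(methoxymethoxy)phenoxy]-6-heptyl-4-methoxybenzoate, via dilithio dianion 13 (not isolated)
Conditions: 11 added to LDA (3 equiv), THF, −78 °C; then DMPU, n-C6H13I (4 equiv), −78 to −40 °C; AcOH quench
Reagents that add atoms: 1-iodohexane (12), CCCCCCI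
Why: LDA removes one proton from each benzylic methyl group, because each carbanion is delocalised into its ortho tert-butyl ester as a lithium-chelated extended enolate, and the two sites lie on rings insulated by the ether oxygen, so the second deprotonation is not penalised by the first. Each carbanion then displaces iodide from 1-iodohexane in an SN2 step that DMPU accelerates, creating the first-to-second carbon bond of each chain; the closest known reaction type is lateral lithiation and alkylation of ortho-toluate (orsellinate) esters with primary halides, here run at two sites of one molecule. No ring is closed and no stereocentre is formed. Site selectivity is needed against the ring hydrogens, above all C3′–H between OMOM and OAr, and against the ester carbonyls: an amide base at −78 °C is too slow for ortho-metalation of alkoxyarenes, and each tert-butyl ester is shielded by two ortho substituents. Each methyl group is meta to the ether bridge, so neither carbanion can reach the ester or the ipso carbon of the other ring, which excludes Claisen-type closure and Truce–Smiles migration by geometry. Monoalkylation should hold because the secondary benzylic position of the product is more hindered and less acidic and only a small excess of base is present.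

Step 10
Reactants: 14 protected target
Product: 16 2-(4-carboxy-3-heptyl-5-hydroxy-2-methoxyphenoxy)-6-heptyl-4-methoxybenzoic acid (target CNP0151337.0), via free phenol diester 15 (not isolated)
Conditions: conc. HCl (cat.), MeOH–CH2Cl2, 40 °C; evaporate; then TFA–CH2Cl2 (1:3), Et3SiH (3 equiv), 0 °C to rt
Reagents that add atoms: none
Why: Acid-catalysed acetal exchange in methanol removes the MOM group first and carries its CH2 unit away as volatile dimethoxymethane, so no formaldehyde equivalent is left when trifluoroacetic acid cleaves both tert-butyl esters by the AAL1 path, with triethylsilane trapping the tert-butyl cation, at a temperature low enough to spare the decarboxylation-prone acids.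

Compound list
1 | methyl orsellinate (methyl 2,4-dihydroxy-6-methylbenzoate) | COC(=O)c1c(C)cc(O)cc1O | starting material
2 | methyl 2-hydroxy-4-methoxy-6-methylbenzoate | COC(=O)c1c(C)cc(OC)cc1O | intermediate
3 | 2-hydroxy-4-methoxy-6-methylbenzoic acid | Cc1cc(OC)cc(O)c1C(=O)O | intermediate
4 | methyl 5-bromo-2,4-dihydroxy-6-methylbenzoate | COC(=O)c1c(C)c(Br)c(O)cc1O | intermediate
5 | methyl 2,4-dihydroxy-5-methoxy-6-methylbenzoate | COC(=O)c1c(C)c(OC)c(O)cc1O | intermediate
6 | methyl 2-hydroxy-4-[(2-hydroxy-4-methoxy-6-methylbenzoyl)oxy]-5-methoxy-6-methylbenzoate | COC(=O)c1c(C)c(OC)c(OC(=O)c2c(C)cc(OC)cc2O)cc1O | intermediate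
7 | 2-[5-hydroxy-2-methoxy-4-(methoxycarbonyl)-3-methylphenoxy]-4-methoxy-6-methylbenzoic acid (present as potassium salt, not isolated) | COC(=O)c1c(C)c(OC)c(Oc2cc(OC)cc(C)c2C(=O)O)cc1O | intermediate
8 | 2-(4-carboxy-5-hydroxy-2-methoxy-3-methylphenoxy)-4-methoxy-6-methylbenzoic acid | Cc1cc(OC)cc(Oc2cc(O)c(C(=O)O)c(C)c2OC)c1C(=O)O | intermediate
9 | tert-butyl 2-[4-(tert-butoxycarbonyl)-5-hydroxy-2-methoxy-3-methylphenoxy]-4-methoxy-6-methylbenzoate | Cc1cc(OC)cc(Oc2cc(O)c(C(=O)OC(C)(C)C)c(C)c2OC)c1C(=O)OC(C)(C)C | intermediate
10 | chloromethyl methyl ether | COCCl | starting material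
11 | tert-butyl 2-[4-(tert-butoxycarbonyl)-2-methoxy-5-(methoxymethoxy)-3-methylphenoxy]-4-methoxy-6-methylbenzoate | Cc1cc(OC)cc(Oc2cc(OCOC)c(C(=O)OC(C)(C)C)c(C)c2OC)c1C(=O)OC(C)(C)C | intermediate
12 | 1-iodohexane | CCCCCCI | starting material
13 | dilithio derivative of 11, lithiated at both benzylic methyl groups (not isolated) | [Li]Cc1cc(OC)cc(Oc2cc(OCOC)c(C(=O)OC(C)(C)C)c(C[Li])c2OC)c1C(=O)OC(C)(C)C | intermediate
14 | tert-butyl 2-[4-(tert-butoxycarbonyl)-3-heptyl-2-methoxy-5-(methoxymethoxy)phenoxy]-6-heptyl-4-methoxybenzoate | CCCCCCCc1cc(OC)cc(Oc2cc(OCOC)c(C(=O)OC(C)(C)C)c(CCCCCCC)c2OC)c1C(=O)OC(C)(C)C | intermediate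
15 | tert-butyl 2-[4-(tert-butoxycarbonyl)-3-heptyl-5-hydroxy-2-methoxyphenoxy]-6-heptyl-4-methoxybenzoate (not isolated) | CCCCCCCc1cc(OC)cc(Oc2cc(O)c(C(=O)OC(C)(C)C)c(CCCCCCC)c2OC)c1C(=O)OC(C)(C)C | intermediate
16 | 2-(4-carboxy-3-heptyl-5-hydroxy-2-methoxyphenoxy)-6-heptyl-4-methoxybenzoic acid | CCCCCCCc1cc(OC)cc(Oc2cc(O)c(C(=O)O)c(CCCCCCC)c2OC)c1C(=O)O | target

Total step count: 10. Longest linear sequence: 8 (steps 3 to 10, from 1).

Steps most likely to fail

Step 9. The ring B methyl group stands next to the donor methoxy group at C5′ and may be deprotonated incompletely. Displacement on an unactivated primary iodide may also be slower than decay of the anions by proton return or loss of tert-butoxide. Either would leave half-alkylated mixtures. The fallback runs from 11 back to 14. The same dianion 13 is intercepted at −78 °C by the far more reactive allylic halide (E)-1-bromohex-2-ene. This should give tert-butyl 2-{4-(tert-butoxycarbonyl)-3-[(E)-hept-3-enyl]-2-methoxy-5-(methoxymethoxy)phenoxy}-6-[(E)-hept-3-enyl]-4-methoxybenzoate F1. Hydrogenation (H2, Pd/C, EtOAc) then saturates both chains to 14.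

Step 4. The C–Br bond is flanked on both sides and sits in an electron-rich bis-phenoxide, so C–O coupling may stall and reductive loss of bromine may take over. Imperfect site selectivity in step 3 would also be carried through. The fallback runs from 1 back to 5 and replaces steps 3 and 4.
- Selective benzylation of O4 (BnBr, K2CO3, acetone) gives methyl 4-(benzyloxy)-2-hydroxy-6-methylbenzoate F2.
- Elbs persulfate oxidation (K2S2O8, aq NaOH–pyridine, rt) oxidises para to the only free phenol, at C5, and gives potassium 2-(benzyloxy)-5-hydroxy-4-(methoxycarbonyl)-3-methylphenyl sulfate F3.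
- Warm dilute HCl hydrolyses F3 to methyl 4-(benzyloxy)-2,5-dihydroxy-6-methylbenzoate F4.
- MeI and K2CO3 methylate the non-chelated C5 hydroxyl to give methyl 4-(benzyloxy)-2-hydroxy-5-methoxy-6-methylbenzoate F5.
- Hydrogenolysis (H2, Pd/C) frees O4 and gives 5.

Step 6. Deprotonation of the C2′ hydroxyl would switch off ipso attack on ring B, and traces of water would cleave the depside ester before the aryl shift. The fallback runs from 2 and 5 back to 8 and forms the ether bond intermolecularly. Phenol 2 is converted with Tf2O and pyridine into methyl 4-methoxy-2-methyl-6-(trifluoromethylsulfonyloxy)benzoate F6. A Buchwald–Hartwig-type C–O coupling with the non-chelated C4 hydroxyl of 5 (Pd2(dba)3, t-BuXPhos, K3PO4, toluene, 100 °C) should give methyl 2-[5-hydroxy-2-methoxy-4-(methoxycarbonyl)-3-methylphenoxy]-4-methoxy-6-methylbenzoate F7. KOH in DMSO–H2O at 90 °C then saponifies both methyl esters to 8.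

Further compounds
F1 | step 9 | tert-butyl 2-{4-(tert-butoxycarbonyl)-3-[(E)-hept-3-enyl]-2-methoxy-5-(methoxymethoxy)phenoxy}-6-[(E)-hept-3-enyl]-4-methoxybenzoate | CCC/C=C/CCc1cc(OC)cc(Oc2cc(OCOC)c(C(=O)OC(C)(C)C)c(CC/C=C/CCC)c2OC)c1C(=O)OC(C)(C)C
F2 | step 4 | methyl 4-(benzyloxy)-2-hydroxy-6-methylbenzoate | COC(=O)c1c(C)cc(OCc2ccccc2)cc1O
F3 | step 4 | potassium 2-(benzyloxy)-5-hydroxy-4-(methoxycarbonyl)-3-methylphenyl sulfate | COC(=O)c1c(C)c(OS(=O)(=O)[O-])c(OCc2ccccc2)cc1O.[K+]
F4 | step 4 | methyl 4-(benzyloxy)-2,5-dihydroxy-6-methylbenzoate | COC(=O)c1c(C)c(O)c(OCc2ccccc2)cc1O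
F5 | step 4 | methyl 4-(benzyloxy)-2-hydroxy-5-methoxy-6-methylbenzoate | COC(=O)c1c(C)c(OC)c(OCc2ccccc2)cc1O
F6 | step 6 | methyl 4-methoxy-2-methyl-6-(trifluoromethylsulfonyloxy)benzoate | COC(=O)c1c(C)cc(OC)cc1OS(=O)(=O)C(F)(F)F
F7 | step 6 | methyl 2-[5-hydroxy-2-methoxy-4-(methoxycarbonyl)-3-methylphenoxy]-4-methoxy-6-methylbenzoate | COC(=O)c1c(C)c(OC)c(Oc2cc(OC)cc(C)c2C(=O)OC)cc1O
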